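The route is cut at the two bonds that leave neighbouring atoms of ring A, O1–C8a and C4–C4a. In one operation a 3,5-dimethoxy-6-prenylbenzyne takes up the silyl ether of ethyl (S)-3-hydroxy-3-phenylpropanoate: the alkoxide oxygen adds at C8a and the aryl anion born at C4a closes pyranone ring C on the ester carbonyl, so C2 arrives already set. The step exploits the C5 oxygen of ring A, which flanks the aryne and places the anion at C4a, and the 1,3-relation of O1 to the C4 carbonyl. The precursor is an ortho-silylaryl triflate made by two directed ortho-metalations of a 3,5-dimethoxyphenyl carbamate. Selective O5 demethylation and alkene hydration finish the route.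

Key step: step 5

Remark: flavanone numbering is used throughout (O1, C2, C3, C4, C4a, C5 to C8, C8a; ring A is the benzo ring, ring C the pyranone). The single stereocentre, C2, is S and is taken from commercial ethyl (S)-3-hydroxy-3-phenylpropanoate.

Step 1
Reactants: 1 3,5-dimethoxyphenol
Product: 2 3,5-dimethoxyphenyl N-isopropylcarbamate
Conditions: i-PrNCO, Et3N (cat.), CH2Cl2, rt
Reagents that add atoms: isopropyl isocyanate, CC(C)N=C=O
Why: Amine-catalysed addition of the phenol to the isocyanate (carbamoylation) should give the N-isopropyl carbamate, which serves as the directing group for ortho-metalation and as a mildly cleavable mask of the oxygen that becomes the triflate.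

Step 2
Reactants: 2 3,5-dimethoxyphenyl N-isopropylcarbamate; 3 prenyl bromide (1-bromo-3-methylbut-2-ene)
Product: 9 3,5-dimethoxy-2-(3-methylbut-2-en-1-yl)-6-(trimethylsilyl)phenyl N-isopropylcarbamate, via N-silyl carbamate 4 (not isolated), via first aryllithium 5 (not isolated), via C-silyl N-silyl carbamate 6 (not isolated), via second aryllithium 7 (not isolated), via N-silyl prenyl carbamate 8 (not isolated)
Conditions: TBSOTf, TMEDA, Et2O, 0 °C to rt; n-BuLi (2.1 equiv), TMEDA, −78 °C; TMSCl (1.1 equiv), −78 °C to rt; n-BuLi (1.2 equiv), TMEDA, −78 °C; 3, −78 to −20 °C; aq NaHSO4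
Reagents that add atoms: chlorotrimethylsilane, C[Si](C)(C)Cl
Why: Iterative directed ortho-metalation in one flask: after N-silylation (4) the carbamate, reinforced each time by the adjacent methoxy group, should direct lithiation first to one flank (5, silylated to 6) and then, with that flank blocked, to the other (7), whose SN2 alkylation with 3 gives 8 and, after hydrolytic loss of the N-silyl group, 9, while the position between the two methoxy groups lacks the stronger carbamate director.

Step 3
Reactants: 9 3,5-dimethoxy-2-(3-methylbut-2-en-1-yl)-6-(trimethylsilyl)phenyl N-isopropylcarbamate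
Product: 11 3,5-dimethoxy-2-(3-methylbut-2-en-1-yl)-6-(trimethylsilyl)phenyl trifluoromethanesulfonate, via silyl phenol 10 (not isolated)
Conditions: DBU, Et2NH, MeCN, 40 °C; then PhNTf2, rt
Reagents that add atoms: N-phenylbis(trifluoromethanesulfonimide), O=S(=O)(N(c1ccccc1)S(=O)(=O)C(F)(F)F)C(F)(F)F
Why: DBU-induced E1cB cleavage of the N–H carbamate should release the phenoxide of 10 and isopropyl isocyanate, which Et2NH scavenges as a urea, and O-triflation of the phenoxide then gives the ortho-silylaryl triflate aryne precursor.

Step 4
Reactants: 12 ethyl (S)-3-hydroxy-3-phenylpropanoate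
Product: 13 ethyl (S)-3-phenyl-3-[(trimethylsilyl)oxy]propanoate
Conditions: TMSCl, imidazole, CH2Cl2, 0 °C to rt
Reagents that add atoms: chlorotrimethylsilane, C[Si](C)(C)Cl
Why: Standard O-silylation of a secondary alcohol, which removes the only O–H donor from the key step and turns the nucleophile into a fluoride-releasable alkoxide without touching the stereocentre.

Step 5
Reactants: 11 3,5-dimethoxy-2-(3-methylbut-2-en-1-yl)-6-(trimethylsilyl)phenyl trifluoromethanesulfonate; 13 ethyl (S)-3-phenyl-3-[(trimethylsilyl)oxy]propanoate
Product: 16 (S)-5,7-dimethoxy-8-(3-methylbut-2-en-1-yl)-2-phenylchroman-4-one, via aryne 14 (not isolated), via aryl anion 15 (not isolated)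
Conditions: CsF, 18-crown-6, THF, 0 °C to rt
Reagents that add atoms: none
Why: Proposed new method: fluoride removes the aryl silyl group of 11 with loss of triflate to give aryne 14 and frees the alkoxide of 13, which adds through oxygen to the aryne carbon next to the prenyl-bearing carbon (the future C8a) to give aryl anion 15, and this anion attacks the ethyl ester in a 6-exo-trig addition–elimination that forms the C4–C4a bond and closes ring C. The closest known reaction type is the CsF-mediated annulation of arynes with salicylate esters to xanthones (nucleophilic addition to the aryne followed by intramolecular acyl substitution), extended here from a phenoxide to an aliphatic β-oxido ester. No stereocentre is made: C2 comes from 12 and keeps its S configuration because its C–O bond is never broken. The step needs regioselective addition to an unsymmetrical aryne, and the C5 methoxy group beside one aryne carbon secures it, since the aryne distortion model places the incoming oxygen at the remote carbon and the negative charge ortho to the inductively withdrawing oxygen, against only a modest steric bias from the prenyl CH2. It also needs ring closure to outrun protonation and a medium that stays non-basic, which the silyl ether secures by removing all O–H donors and by capturing the expelled ethoxide as EtOSiMe3 before it can open ring C by retro-oxa-Michael reaction and erode the ee.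

Step 6
Reactants: 16 (S)-5,7-dimethoxy-8-(3-methylbut-2-en-1-yl)-2-phenylchroman-4-one
Product: 17 (S)-5-hydroxy-7-methoxy-8-(3-methylbut-2-en-1-yl)-2-phenylchroman-4-one
Conditions: BCl3, CH2Cl2, −78 to −20 °C; aq NaHCO3
Reagents that add atoms: none
Why: Chelation-controlled aryl methyl ether cleavage: BCl3 should bind the C4 carbonyl and the peri C5 methoxy oxygen in a six-membered chelate so that chloride removes only that methyl group, leaving the C7 methoxy group, the alkene and, at low temperature, the C2 stereocentre untouched.

Step 7
Reactants: 17 (S)-5-hydroxy-7-methoxy-8-(3-methylbut-2-en-1-yl)-2-phenylchroman-4-one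
Product: 18 (S)-5-hydroxy-8-(3-hydroxy-3-methylbutyl)-7-methoxy-2-phenylchroman-4-one
Conditions: Co(acac)2 (cat.), PhSiH3, O2 (1 atm), THF/i-PrOH, rt
Reagents that add atoms: dioxygen, O=O
Why: Mukaiyama hydration (hydrogen atom transfer from a cobalt hydride, capture of the tertiary radical by O2, reduction of the peroxide by the silane) should add water in the Markovnikov sense to the trisubstituted alkene under neutral conditions that leave the ketone, the chelated phenol and C2 alone.

Compound list
1 | 3,5-dimethoxyphenol | COc1cc(O)cc(OC)c1 | starting material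
2 | 3,5-dimethoxyphenyl N-isopropylcarbamate | COc1cc(OC)cc(OC(=O)NC(C)C)c1 | intermediate
3 | prenyl bromide (1-bromo-3-methylbut-2-ene) | CC(C)=CCBr | starting material
4 | 3,5-dimethoxyphenyl N-(tert-butyldimethylsilyl)-N-isopropylcarbamate | COc1cc(OC)cc(OC(=O)N(C(C)C)[Si](C)(C)C(C)(C)C)c1 | intermediate
5 | first aryllithium, lithiated between the carbamate and a methoxy group | COc1cc(OC)c([Li])c(OC(=O)N(C(C)C)[Si](C)(C)C(C)(C)C)c1 | intermediate
6 | 3,5-dimethoxy-2-(trimethylsilyl)phenyl N-(tert-butyldimethylsilyl)-N-isopropylcarbamate | COc1cc(OC)c([Si](C)(C)C)c(OC(=O)N(C(C)C)[Si](C)(C)C(C)(C)C)c1 | intermediate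
7 | second aryllithium, lithiated at the remaining position ortho to the carbamate | COc1cc(OC)c([Si](C)(C)C)c(OC(=O)N(C(C)C)[Si](C)(C)C(C)(C)C)c1[Li] | intermediate
8 | 3,5-dimethoxy-2-(3-methylbut-2-en-1-yl)-6-(trimethylsilyl)phenyl N-(tert-butyldimethylsilyl)-N-isopropylcarbamate | COc1cc(OC)c([Si](C)(C)C)c(OC(=O)N(C(C)C)[Si](C)(C)C(C)(C)C)c1CC=C(C)C | intermediate
9 | 3,5-dimethoxy-2-(3-methylbut-2-en-1-yl)-6-(trimethylsilyl)phenyl N-isopropylcarbamate | COc1cc(OC)c([Si](C)(C)C)c(OC(=O)NC(C)C)c1CC=C(C)C | intermediate
10 | 3,5-dimethoxy-2-(3-methylbut-2-en-1-yl)-6-(trimethylsilyl)phenol | COc1cc(OC)c([Si](C)(C)C)c(O)c1CC=C(C)C | intermediate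
11 | 3,5-dimethoxy-2-(3-methylbut-2-en-1-yl)-6-(trimethylsilyl)phenyl trifluoromethanesulfonate | COc1cc(OC)c([Si](C)(C)C)c(OS(=O)(=O)C(F)(F)F)c1CC=C(C)C | intermediate
12 | ethyl (S)-3-hydroxy-3-phenylpropanoate | CCOC(=O)C[C@H](O)c1ccccc1 | starting material
13 | ethyl (S)-3-phenyl-3-[(trimethylsilyl)oxy]propanoate | CCOC(=O)C[C@H](O[Si](C)(C)C)c1ccccc1 | intermediate
14 | 3,5-dimethoxy-6-(3-methylbut-2-en-1-yl)benzyne | COC1=CC(OC)=C(CC=C(C)C)C#C1 | intermediate
15 | cesium aryl anion of ethyl (S)-3-[3,5-dimethoxy-2-(3-methylbut-2-en-1-yl)phenoxy]-3-phenylpropanoate, carbanion ortho to the ether oxygen and to a methoxy group | CCOC(=O)C[C@H](Oc1[c-]c(OC)cc(OC)c1CC=C(C)C)c1ccccc1.[Cs+] | intermediate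
16 | (S)-5,7-dimethoxy-8-(3-methylbut-2-en-1-yl)-2-phenylchroman-4-one | COc1cc(OC)c2c(c1CC=C(C)C)O[C@H](c1ccccc1)CC2=O | intermediate
17 | (S)-5-hydroxy-7-methoxy-8-(3-methylbut-2-en-1-yl)-2-phenylchroman-4-one | COc1cc(O)c2c(c1CC=C(C)C)O[C@H](c1ccccc1)CC2=O | intermediate
18 | (S)-5-hydroxy-8-(3-hydroxy-3-methylbutyl)-7-methoxy-2-phenylchroman-4-one | COc1cc(O)c2c(c1CCC(C)(C)O)O[C@H](c1ccccc1)CC2=O | target

Total step count: 7
Longest linear sequence: 6 (steps 1, 2, 3, 5, 6, 7)

Steps most likely to fail

Step 5 (key step). Three processes could spoil it: the aryl anion could be protonated, or could abstract the ester α-proton with β-elimination of the aryloxide, before it closes ring C; the alkoxide could add at the wrong aryne carbon; and base-mediated opening and re-closure of ring C could erode the ee. The fallback uses known chemistry, sets out from 11 and the free hydroxy ester 12, and comes back at 16. Aryne generation from 11 with CsF in MeCN in the presence of 12 should give, by O-arylation of the alcohol and protonation of the aryl anion, ethyl (S)-3-[3,5-dimethoxy-2-(3-methylbut-2-en-1-yl)phenoxy]-3-phenylpropanoate F1. Saponification with LiOH in THF/water at 0 °C should give (S)-3-[3,5-dimethoxy-2-(3-methylbut-2-en-1-yl)phenoxy]-3-phenylpropanoic acid F2. TFAA in CH2Cl2 at 0 °C should then close ring C by intramolecular Friedel–Crafts acylation at the only free position ortho to the ether oxygen, giving 16.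

Step 2. The risks are incomplete first silylation leading to mixed substitution patterns, migration of the carbamoyl group to carbon (anionic ortho-Fries) on warming, and SN2' or Wurtz-type reaction of the hindered aryllithium with the allylic bromide. The fallback sets out from 2 and comes back at 9. The first half of step 2 alone, stopped with aqueous NaHSO4 after the TMSCl quench, should give 3,5-dimethoxy-2-(trimethylsilyl)phenyl N-isopropylcarbamate F3 after isolation. Renewed N-silylation and lithiation (through 6 and 7) with an iodine quench should give 2-iodo-3,5-dimethoxy-6-(trimethylsilyl)phenyl N-(tert-butyldimethylsilyl)-N-isopropylcarbamate F4 in the flask and, after hydrolytic work-up, 2-iodo-3,5-dimethoxy-6-(trimethylsilyl)phenyl N-isopropylcarbamate F5. Stille coupling of F5 with tributyl(3-methylbut-2-en-1-yl)stannane (CC(C)=CC[Sn](CCCC)(CCCC)CCCC; Pd(PPh3)4, CuI, CsF, DMF, 45 °C) should deliver 9.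

Step 6. The risks are Lewis-acid-promoted opening of ring C to the chalcone and re-closure with loss of ee, addition of HCl to the prenyl alkene, and over-demethylation at O7. The fallback sets out from 16 and comes back at 18. Mukaiyama hydration of 16 under the step 7 conditions, with the alkene thus removed before any Lewis acid is used, should give (S)-8-(3-hydroxy-3-methylbutyl)-5,7-dimethoxy-2-phenylchroman-4-one F6. MgI2 etherate in THF at 45 °C should then remove only the peri methyl group by iodide attack on the magnesium chelate, giving 18 directly.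

Further compounds
F1 | step 5 | ethyl (S)-3-[3,5-dimethoxy-2-(3-methylbut-2-en-1-yl)phenoxy]-3-phenylpropanoate | CCOC(=O)C[C@H](Oc1cc(OC)cc(OC)c1CC=C(C)C)c1ccccc1
F2 | step 5 | (S)-3-[3,5-dimethoxy-2-(3-methylbut-2-en-1-yl)phenoxy]-3-phenylpropanoic acid | OC(=O)C[C@H](Oc1cc(OC)cc(OC)c1CC=C(C)C)c1ccccc1
F3 | step 2 | 3,5-dimethoxy-2-(trimethylsilyl)phenyl N-isopropylcarbamate | COc1cc(OC)c([Si](C)(C)C)c(OC(=O)NC(C)C)c1
F4 | step 2 | 2-iodo-3,5-dimethoxy-6-(trimethylsilyl)phenyl N-(tert-butyldimethylsilyl)-N-isopropylcarbamate | COc1cc(OC)c([Si](C)(C)C)c(OC(=O)N(C(C)C)[Si](C)(C)C(C)(C)C)c1I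
F5 | step 2 | 2-iodo-3,5-dimethoxy-6-(trimethylsilyl)phenyl N-isopropylcarbamate | COc1cc(OC)c([Si](C)(C)C)c(OC(=O)NC(C)C)c1I
F6 | step 6 | (S)-8-(3-hydroxy-3-methylbutyl)-5,7-dimethoxy-2-phenylchroman-4-one | COc1cc(OC)c2c(c1CCC(C)(C)O)O[C@H](c1ccccc1)CC2=O
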